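**Retrosynthetic overview**
- Do not benzylate a pre-formed bibenzyl (batatasin III); instead build the pentasubstituted central ring de novo, with every substituent placed by the annulation.
- Key step: Danheiser benzannulation of a 3,4-disubstituted cyclobutenone with a 1-methoxyalkyne. It delivers the free, doubly flanked OH, the meta OMe and the ring H directly, so the central ring needs no protection or selective O-methylation.
- Cyclobutenone: aldoketene/ethoxyacetylene [2+2], then Stork–Danheiser addition–transposition to install the aryl-ethyl chain.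
- Ynol ether: benzylation of in-situ lithium methoxyacetylide.
- Ring order: four-membered ring first, central benzene ring second, global O-debenzylation last.

Assumption: the target has no stereocentres (achiral), so "single enantiomer" is moot; intermediates 7 and 12 are racemic at one carbon that becomes aromatic in step 7.

---

**Step 1**
Reactants: 1 chloroacetaldehyde dimethyl acetal; 2 4-(benzyloxy)benzyl bromide
Product: 3 1-(benzyloxy)-4-(3-methoxyprop-2-yn-1-yl)benzene
Conditions: LiNEt2 (3 equiv), THF, 0 °C; then 2 (0.8 equiv), HMPA, −78 → −20 °C; NaHCO3 work-up, Et3N-deactivated SiO2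
Reagents that add atoms: none (both carbon fragments are numbered reactants)
Why: Double dehydrohalogenation/dealkoxylation of the chloroacetal gives LiC≡COMe in situ, which is C-alkylated by the reactive benzylic bromide (acetylide SN2 alkylation); low temperature limits N-benzylation of the liberated Et2NH and propargyl–allenyl isomerisation.

**Step 2**
Reactants: 4 3-[4-(benzyloxy)phenyl]propanoic acid
Product: 5 3-[4-(benzyloxy)phenyl]propanoyl chloride
Conditions: (COCl)2, cat. DMF, CH2Cl2, 0 °C → rt; concentrate, use crude
Reagents that add atoms: oxalyl chloride, ClC(=O)C(=O)Cl (Cl)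
Why: Standard Vilsmeier-catalysed acid chloride formation; the benzyl ether is inert.

**Step 3**
Reactants: 5 acid chloride; 6 ethoxyacetylene (commercial hexanes solution, 2.5 equiv)
Product: 7 (±)-4-[4-(benzyloxy)benzyl]-3-ethoxycyclobut-2-en-1-one
Conditions: Et3N (1.3 equiv), Et2O, slow addition of 5, 0 °C → rt
Reagents that add atoms: none (6 is a numbered reactant)
Why: Et3N dehydrohalogenates 5 to the monoalkylketene, which undergoes thermal ketene–alkyne [2+2] cycloaddition; the nucleophilic terminal alkyne carbon bonds to the ketene carbonyl carbon, giving the 3-ethoxy-4-substituted cyclobutenone (the racemic C4 centre is inconsequential).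

**Step 4**
Reactants: 8 2-(3-hydroxyphenyl)ethanol; 9 benzyl bromide
Product: 10 2-[3-(benzyloxy)phenyl]ethanol
Conditions: K2CO3, acetone, reflux
Reagents that add atoms: none (9 is a numbered reactant)
Why: Williamson etherification; only the phenol is deprotonated by K2CO3, so O-benzylation is chemoselective over the primary alcohol.

**Step 5**
Reactants: 10 2-[3-(benzyloxy)phenyl]ethanol
Product: 11 1-(benzyloxy)-3-(2-bromoethyl)benzene
Conditions: CBr4, PPh3, CH2Cl2, 0 °C → rt
Reagents that add atoms: carbon tetrabromide, BrC(Br)(Br)Br (Br)
Why: Appel bromination of a primary alcohol under neutral conditions that leave the benzyl ether untouched.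

**Step 6**
Reactants: 11 bromide; 7 ethoxycyclobutenone
Product: 12 (±)-4-[4-(benzyloxy)benzyl]-3-{2-[3-(benzyloxy)phenyl]ethyl}cyclobut-2-en-1-one
Conditions: 11, Mg, THF; anhydrous CeCl3, −78 °C; then 7, −78 → 0 °C; then 1 M HCl, THF, 0 °C → rt
Reagents that add atoms: water, O (oxygen of the new C=O)
Why: Stork–Danheiser alkylative transposition: 1,2-addition of the organocerium/Grignard to the vinylogous ester, then acid hydrolysis of the enol ether and dehydration, moves the carbonyl to the former C3. C4 enolisation is disfavoured because it would give an antiaromatic cyclobutadienolate, which also prevents scrambling of the double bond.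

**Step 7 (key step)**
Reactants: 12 cyclobutenone; 3 methoxyalkyne (1.3 equiv)
Product: 13 2,6-bis[4-(benzyloxy)benzyl]-3-{2-[3-(benzyloxy)phenyl]ethyl}-5-methoxyphenol
Conditions: toluene, 80 → 110 °C, sealed tube; then KOH, MeOH, rt (cleaves any aryl ester formed from 13 and the vinylketene)
Reagents that add atoms: none
Why: Danheiser benzannulation, a cascade of 4π ring opening of 12 (C4 benzyl rotates outward) to the vinylketene, regioselective [2+2] with the ynol ether, 4π opening, 6π electrocyclisation and tautomerisation. The ketene carbon becomes C–OH, the alkyne's benzyl sits between OH and OMe, old C2–H becomes the lone aryl H, old C3 carries the aryl-ethyl chain and old C4 carries the second benzyl ortho to OH.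

**Step 8**
Reactants: 13 tris-benzyl ether
Product: 14 Bulbocodin D, 2,6-bis(4-hydroxybenzyl)-3-[2-(3-hydroxyphenyl)ethyl]-5-methoxyphenol
Conditions: H2 (1 atm), 10% Pd/C, EtOAc–MeOH, rt
Reagents that add atoms: none
Why: Catalytic hydrogenolysis cleaves the three aryl benzyl ethers; the diarylmethane and bibenzyl C–C bonds and the aryl methyl ether are stable.

---

**Compound list**
1 | chloroacetaldehyde dimethyl acetal | COC(OC)CCl | starting material
2 | 4-(benzyloxy)benzyl bromide | BrCc1ccc(OCc2ccccc2)cc1 | starting material
3 | 1-(benzyloxy)-4-(3-methoxyprop-2-yn-1-yl)benzene | COC#CCc1ccc(OCc2ccccc2)cc1 | intermediate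
4 | 3-[4-(benzyloxy)phenyl]propanoic acid | OC(=O)CCc1ccc(OCc2ccccc2)cc1 | starting material
5 | 3-[4-(benzyloxy)phenyl]propanoyl chloride | ClC(=O)CCc1ccc(OCc2ccccc2)cc1 | intermediate
6 | ethoxyacetylene | CCOC#C | starting material
7 | (±)-4-[4-(benzyloxy)benzyl]-3-ethoxycyclobut-2-en-1-one | CCOC1=CC(=O)C1Cc1ccc(OCc2ccccc2)cc1 | intermediate
8 | 2-(3-hydroxyphenyl)ethanol | OCCc1cccc(O)c1 | starting material
9 | benzyl bromide | BrCc1ccccc1 | starting material
10 | 2-[3-(benzyloxy)phenyl]ethanol | OCCc1cccc(OCc2ccccc2)c1 | intermediate
11 | 1-(benzyloxy)-3-(2-bromoethyl)benzene | BrCCc1cccc(OCc2ccccc2)c1 | intermediate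
12 | (±)-4-[4-(benzyloxy)benzyl]-3-{2-[3-(benzyloxy)phenyl]ethyl}cyclobut-2-en-1-one | O=C1C=C(CCc2cccc(OCc3ccccc3)c2)C1Cc1ccc(OCc2ccccc2)cc1 | intermediate
13 | 2,6-bis[4-(benzyloxy)benzyl]-3-{2-[3-(benzyloxy)phenyl]ethyl}-5-methoxyphenol | COc1cc(CCc2cccc(OCc3ccccc3)c2)c(Cc2ccc(OCc3ccccc3)cc2)c(O)c1Cc1ccc(OCc2ccccc2)cc1 | intermediate
14 | Bulbocodin D | COc1cc(CCc2cccc(O)c2)c(Cc2ccc(O)cc2)c(O)c1Cc1ccc(O)cc1 | target

**Total steps:** 8
**Longest linear sequence:** 5 (steps 2 → 3 → 6 → 7 → 8; the 4 → 5 → 6 → 7 → 8 branch is also 5)

**Three steps most likely to fail, with fallbacks**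
1. **Step 7 (benzannulation with a hindered 4-substituted cyclobutenone).** The vinylketene may oligomerise or the cascade may stall. Fallback: run the annulation on the unhindered 3-{2-[3-(benzyloxy)phenyl]ethyl}cyclobut-2-enone (dichloroketene + 4-aryl-1-butyne, then Zn dechlorination) with 3. Then install the second benzyl at the only free ortho position by ortho-specific formylation (MgCl2, Et3N, (CH2O)n) and addition of 4-BnOC6H4MgBr; the final H2/Pd-C step also hydrogenolyses the diarylcarbinol.
2. **Step 3 (aldoketene + ethoxyacetylene [2+2]).** Ketene dimerisation can keep the yield low. Fallback: Ghosez keteniminium [2+2], using the N,N-dimethylamide of 4 (Tf2O, collidine) with 1-(benzyloxy)-3-(but-3-yn-1-yl)benzene and aqueous hydrolysis. This gives 12 directly and bypasses 7 and step 6.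
3. **Step 1 (benzylation of lithium methoxyacetylide).** Competing amine alkylation, allene formation or ynol-ether hydrolysis are possible. Fallback: make the TIPS siloxyalkyne ArCH2C≡COTIPS by Kowalski homologation of methyl [4-(benzyloxy)phenyl]acetate (LiCHBr2; n-BuLi; TIPSCl) and use it in step 7. Then benzylate the free phenol, cleave TIPS (TBAF), O-methylate (MeI, K2CO3) and carry out the same global hydrogenolysis.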